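**Retrosynthetic overview**

1. The C6–O ester bond is made last but one, by Mitsunobu inversion of the axial 6β-allylic alcohol with (2E,4E,6E)-octatrienoic acid; the 6β-alcohol comes from a C6 enone.
2. Ring B is closed by the C8–C9 bond: the enolate of an α-silyloxy aldehyde (C9) adds 6-endo-dig to the β-carbon C8 of a but-2-ynoyl group on C5, and C5 is equilibrated in the same flask.
3. Enabling feature: C9 carries both the oxygen and the formyl carbon C11 and sits on the quaternary C10, so it is the one enolisable aldehyde α-carbon and its adduct cannot enolise back. The C6 carbonyl, conjugated through C7 to C8 (the future Δ7 alkene bearing C12), makes C8 the only electrophilic carbon six atoms away.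
4. Ring A is purchased as 2,2,6-trimethylcyclohexanone. C10 is set by decarboxylative asymmetric allylation; the allyl group becomes C9/C11 and the ketone carbon becomes C5 (epoxide, Meinwald shift, propynyl addition).
5. Ring order: ring A (bought), then ring B (key step).

Key step: step 9

Remark: drimane numbering is used throughout (ring A = C1–C5, C10; ring B = C5–C10; C11 on C9, C12 on C8). The target SMILES is read as (5S,6S,9R,10S): 5α-H, 10β-CH3, 9α-OH/9β-CHO and an equatorial 6α-acyloxy group.

**Step 1**
Reactants: 1 2,2,6-trimethylcyclohexan-1-one; 2 allyl chloroformate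
Product: 3 allyl 2,6,6-trimethylcyclohex-1-en-1-yl carbonate
Conditions: LiN(SiMe3)2, THF, 0 °C; then 2, −78 → 23 °C
Reagents that add atoms: none
Why: O-acylation of the only possible (tetrasubstituted) lithium enolate of 1 with the chloroformate should give the enol carbonate needed for the decarboxylative Tsuji–Trost allylation; no stereocenter is formed.

**Step 2**
Reactants: 3 allyl 2,6,6-trimethylcyclohex-1-en-1-yl carbonate
Product: 4 (R)-2-allyl-2,6,6-trimethylcyclohexan-1-one
Conditions: Pd2(dba)3 (2.5 mol%), (R)-t-Bu-PHOX (6 mol%), THF, 25 °C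
Reagents that add atoms: none
Why: Decarboxylative asymmetric allylic alkylation (Tsuji–Trost type): zerovalent palladium ionises the allyl carbonate, CO2 is lost and the enolate recombines with the π-allyl fragment inside the chiral P,N-ligand sphere, which should set the quaternary C10 as R (ligand antipode chosen from the known sense of induction of this ligand class with 2-alkyl-2-allylcyclohexanones).

**Step 3**
Reactants: 4 (R)-2-allyl-2,6,6-trimethylcyclohexan-1-one
Product: 5 (2R)-2-(1-hydroxyprop-2-en-1-yl)-2,6,6-trimethylcyclohexan-1-one (both carbinol epimers)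
Conditions: SeO2 (0.5 equiv), t-BuOOH, CH2Cl2, 23 °C
Reagents that add atoms: tert-butyl hydroperoxide, CC(C)(C)OO (terminal oxygen source, relayed by SeO2)
Why: Riley-type allylic oxidation (ene reaction of SeO2 at the terminal alkene carbon, then [2,3]-sigmatropic shift) should place oxygen on C9 and restore the terminal alkene, both ketone α-carbons being quaternary and inert; the C9 configuration is immaterial because C9 becomes trigonal in step 9.

**Step 4**
Reactants: 5 (2R)-2-(1-hydroxyprop-2-en-1-yl)-2,6,6-trimethylcyclohexan-1-one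
Product: 6 (2R)-2-[1-(tert-butyldimethylsilyloxy)prop-2-en-1-yl]-2,6,6-trimethylcyclohexan-1-one
Conditions: TBSOTf, 2,6-lutidine, CH2Cl2, 0 °C
Reagents that add atoms: tert-butyldimethylsilyl triflate, CC(C)(C)[Si](C)(C)OS(=O)(=O)C(F)(F)F
Why: Silyl ether formation with the reactive triflate protects the hindered carbinol and blocks retro-aldol cleavage of the β-hydroxy ketone in the basic steps that follow.

**Step 5**
Reactants: 6 (2R)-2-[1-(tert-butyldimethylsilyloxy)prop-2-en-1-yl]-2,6,6-trimethylcyclohexan-1-one
Product: 7 (4R)-4-[1-(tert-butyldimethylsilyloxy)prop-2-en-1-yl]-4,8,8-trimethyl-1-oxaspiro[2.5]octane (epimers at the spiro carbon C5 and at C9)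
Conditions: ClCH2I, MeLi·LiBr, THF, −78 → 23 °C
Reagents that add atoms: chloroiodomethane, ClCI
Why: Chloromethyllithium, made in the flask by iodine–lithium exchange, is small and reactive enough to add to the doubly neopentyl ketone, and the chlorohydrin alkoxide should close to the spiro-epoxide on warming (carbenoid epoxidation, the hindered-ketone counterpart of the Corey–Chaykovsky reaction); the new C5 center is equilibrated later.

**Step 6**
Reactants: 7 (4R)-4-[1-(tert-butyldimethylsilyloxy)prop-2-en-1-yl]-4,8,8-trimethyl-1-oxaspiro[2.5]octane; 8 prop-1-yn-1-ylmagnesium bromide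
Product: 10 1-{2-[1-(tert-butyldimethylsilyloxy)prop-2-en-1-yl]-2,6,6-trimethylcyclohexyl}but-2-yn-1-ol, via aldehyde 9 (not isolated)
Conditions: MgBr2·OEt2, CH2Cl2, 0 °C; then 8, THF, −78 → 0 °C
Reagents that add atoms: none
Why: Meinwald rearrangement (MgBr2 opens the epoxide at the tertiary C5 and a 1,2-hydride shift from C6 gives aldehyde 9), followed in the same flask by Grignard addition of the slim propynyl nucleophile, should install C7, C8 and C12; the C5 and C6 centers are left as mixtures because both are erased later.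

**Step 7**
Reactants: 10 1-{2-[1-(tert-butyldimethylsilyloxy)prop-2-en-1-yl]-2,6,6-trimethylcyclohexyl}but-2-yn-1-ol
Product: 11 1-{2-[1-(tert-butyldimethylsilyloxy)prop-2-en-1-yl]-2,6,6-trimethylcyclohexyl}but-2-yn-1-one
Conditions: Dess–Martin periodinane, NaHCO3, CH2Cl2, 0 → 23 °C
Reagents that add atoms: none
Why: Dess–Martin oxidation of the propargylic alcohol under buffered, non-basic conditions should give the alkynyl ketone without touching the silyl ether or the vinyl group.

**Step 8**
Reactants: 11 1-{2-[1-(tert-butyldimethylsilyloxy)prop-2-en-1-yl]-2,6,6-trimethylcyclohexyl}but-2-yn-1-one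
Product: 12 2-[2-(but-2-ynoyl)-1,3,3-trimethylcyclohexyl]-2-(tert-butyldimethylsilyloxy)acetaldehyde
Conditions: O3, CH2Cl2, −78 °C; then Me2S, −78 → 23 °C
Reagents that add atoms: ozone, [O-][O+]=O
Why: Ozonolysis should be chemoselective for the terminal alkene over the electron-poor conjugated alkyne and, after reductive work-up with Me2S (a phosphine would add to the ynone), unveils C11 as the aldehyde.

**Step 9**
Reactants: 12 2-[2-(but-2-ynoyl)-1,3,3-trimethylcyclohexyl]-2-(tert-butyldimethylsilyloxy)acetaldehyde
Product: 14 (5S,9R,10S)-9-(tert-butyldimethylsilyloxy)-6-oxodrim-7-en-11-al, via cis-fused C5 epimer 13 (not isolated)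
Conditions: 2-tert-butyl-1,1,3,3-tetramethylguanidine (1.0 equiv), MeCN (0.02 M), 4 Å MS, 0 → 50 °C
Reagents that add atoms: none
Why: The hindered guanidine reversibly deprotonates C9–H of the α-silyloxy aldehyde (the most acidic C–H of 12; enolates at C5 or C12 are unproductive and revert), and the enolate adds through C9 to the ynone β-carbon C8, the allenolate then being protonated at C7 to give the ring-bound cis-enone. The closest known reaction type is the base-mediated intramolecular Michael addition (anionic 6-endo-dig cyclisation) of carbonyl enolates to alkynyl ketones, and ring B closes here in this 6-endo-dig mode. C9 is controlled by allylic 1,3-strain in the enolate: the C9=C11 bond eclipses the small C10 methyl group, and because the new C9–C8 bond must form on the side of C5, the formyl group should end cis to the C10 methyl (β) and the silyloxy group α (9R), whatever the configuration at C5. C5 is set thermodynamically, since after closure C9 is quaternary and C5–H is the only acidic ring position, so the base should equilibrate the cis-fused epimer 13 through the C5–C6 dienolate to the trans-fused decalone 14 (5S). The step needs C- over O-attack, 6-endo over 5-exo closure and survival of the formyl group: the first two are secured by the ynone polarisation and the tether (attack through oxygen, at C7 or at C6 would give an eight-membered ring, an anti-Michael five-membered ring or a four-membered ring), the third by a non-nucleophilic base, the adduct being a non-enolisable aldehyde formed irreversibly.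

**Step 10**
Reactants: 14 (5S,9R,10S)-9-(tert-butyldimethylsilyloxy)-6-oxodrim-7-en-11-al
Product: 15 (5S,6R,9R,10S)-9-(tert-butyldimethylsilyloxy)-6-hydroxydrim-7-en-11-al (6β-OH, axial)
Conditions: NaBH4, CeCl3·7H2O, EtOH/H2O, −15 °C
Reagents that add atoms: none
Why: Luche reduction in aqueous ethanol: CeCl3 should hold the electron-poor α-silyloxy aldehyde as its hydrate and activate the enone for 1,2-attack, and hydride should enter C6 from the α face, anti to the syn-axial C4 and C10 methyl groups, to give the axial 6β-alcohol.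

**Step 11**
Reactants: 16 (2E,4E)-hexa-2,4-dienal; 17 triethyl phosphonoacetate
Product: 18 ethyl (2E,4E,6E)-octa-2,4,6-trienoate
Conditions: NaH, THF, 0 → 23 °C
Reagents that add atoms: none
Why: Horner–Wadsworth–Emmons olefination of the dienal with the stabilised phosphonate anion should form the new conjugated double bond with E geometry.

**Step 12**
Reactants: 18 ethyl (2E,4E,6E)-octa-2,4,6-trienoate
Product: 19 (2E,4E,6E)-octa-2,4,6-trienoic acid
Conditions: LiOH, THF/H2O, 23 °C; then HCl (aq) to pH 3
Reagents that add atoms: lithium hydroxide, [Li+].[OH-]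
Why: Saponification of the ethyl ester at room temperature should leave the all-E triene untouched.

**Step 13**
Reactants: 15 (5S,6R,9R,10S)-9-(tert-butyldimethylsilyloxy)-6-hydroxydrim-7-en-11-al; 19 (2E,4E,6E)-octa-2,4,6-trienoic acid
Product: 20 (5S,6S,9R,10S)-9-(tert-butyldimethylsilyloxy)-11-oxodrim-7-en-6-yl (2E,4E,6E)-octa-2,4,6-trienoate
Conditions: PPh3, DIAD, PhMe, 0 → 23 °C
Reagents that add atoms: none
Why: Mitsunobu esterification: the oxyphosphonium ion of the axial, allylic 6β-alcohol should be displaced by the trienoate from the open α face with inversion (SN2), helped by relief of the 1,3-diaxial strain, which sets C6 as the equatorial 6α ester (S); the neopentyl aldehyde and the silyl ether are inert.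

**Step 14**
Reactants: 20 (5S,6S,9R,10S)-9-(tert-butyldimethylsilyloxy)-11-oxodrim-7-en-6-yl (2E,4E,6E)-octa-2,4,6-trienoate
Product: 21 (5S,6S,9R,10S)-9-hydroxy-11-oxodrim-7-en-6-yl (2E,4E,6E)-octa-2,4,6-trienoate (target)
Conditions: HF·pyridine, pyridine/THF, 0 → 23 °C
Reagents that add atoms: none
Why: Fluoride-mediated cleavage of the tertiary silyl ether with buffered HF·pyridine should free the 9α-hydroxyl without harming the allylic ester, the triene or the α-hydroxy aldehyde.

**Compound list**

1 | 2,2,6-trimethylcyclohexan-1-one (racemic) | CC1CCCC(C)(C)C1=O | starting material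
2 | allyl chloroformate | C=CCOC(=O)Cl | starting material
3 | allyl 2,6,6-trimethylcyclohex-1-en-1-yl carbonate | C=CCOC(=O)OC1=C(C)CCCC1(C)C | intermediate
4 | (R)-2-allyl-2,6,6-trimethylcyclohexan-1-one | C=CC[C@@]1(C)CCCC(C)(C)C1=O | intermediate
5 | (2R)-2-(1-hydroxyprop-2-en-1-yl)-2,6,6-trimethylcyclohexan-1-one, both C9 epimers | C=CC(O)[C@@]1(C)CCCC(C)(C)C1=O | intermediate
6 | (2R)-2-[1-(tert-butyldimethylsilyloxy)prop-2-en-1-yl]-2,6,6-trimethylcyclohexan-1-one, both C9 epimers | C=CC(O[Si](C)(C)C(C)(C)C)[C@@]1(C)CCCC(C)(C)C1=O | intermediate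
7 | (4R)-4-[1-(tert-butyldimethylsilyloxy)prop-2-en-1-yl]-4,8,8-trimethyl-1-oxaspiro[2.5]octane, epimers at the spiro carbon (C5) and at C9 | C=CC(O[Si](C)(C)C(C)(C)C)[C@@]1(C)CCCC(C)(C)C12CO2 | intermediate
8 | prop-1-yn-1-ylmagnesium bromide | CC#C[Mg]Br | starting material
9 | 2-[1-(tert-butyldimethylsilyloxy)prop-2-en-1-yl]-2,6,6-trimethylcyclohexane-1-carbaldehyde, quaternary C10 as in 4, epimers at C5 and C9 | C=CC(O[Si](C)(C)C(C)(C)C)[C@@]1(C)CCCC(C)(C)C1C=O | intermediate
10 | 1-{2-[1-(tert-butyldimethylsilyloxy)prop-2-en-1-yl]-2,6,6-trimethylcyclohexyl}but-2-yn-1-ol, quaternary C10 as in 4, epimers at C5, C6 and C9 | C=CC(O[Si](C)(C)C(C)(C)C)[C@@]1(C)CCCC(C)(C)C1C(O)C#CC | intermediate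
11 | 1-{2-[1-(tert-butyldimethylsilyloxy)prop-2-en-1-yl]-2,6,6-trimethylcyclohexyl}but-2-yn-1-one, quaternary C10 as in 4, epimers at C5 and C9 | C=CC(O[Si](C)(C)C(C)(C)C)[C@@]1(C)CCCC(C)(C)C1C(=O)C#CC | intermediate
12 | 2-[2-(but-2-ynoyl)-1,3,3-trimethylcyclohexyl]-2-(tert-butyldimethylsilyloxy)acetaldehyde, quaternary C10 as in 4, epimers at C5 and C9 | O=CC(O[Si](C)(C)C(C)(C)C)[C@@]1(C)CCCC(C)(C)C1C(=O)C#CC | intermediate
13 | (5R,9R,10S)-9-(tert-butyldimethylsilyloxy)-6-oxodrim-7-en-11-al (cis-fused, 5β-H) | O=C1C=C(C)[C@](O[Si](C)(C)C(C)(C)C)(C=O)[C@@]2(C)CCCC(C)(C)[C@@H]12 | intermediate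
14 | (5S,9R,10S)-9-(tert-butyldimethylsilyloxy)-6-oxodrim-7-en-11-al (trans-fused; 9α-OSi, 9β-CHO) | O=C1C=C(C)[C@](O[Si](C)(C)C(C)(C)C)(C=O)[C@@]2(C)CCCC(C)(C)[C@H]12 | intermediate
15 | (5S,6R,9R,10S)-9-(tert-butyldimethylsilyloxy)-6-hydroxydrim-7-en-11-al (6β-OH) | O[C@@H]1C=C(C)[C@](O[Si](C)(C)C(C)(C)C)(C=O)[C@@]2(C)CCCC(C)(C)[C@H]12 | intermediate
16 | (2E,4E)-hexa-2,4-dienal (sorbaldehyde) | C/C=C/C=C/C=O | starting material
17 | triethyl phosphonoacetate | CCOC(=O)CP(=O)(OCC)OCC | starting material
18 | ethyl (2E,4E,6E)-octa-2,4,6-trienoate | C/C=C/C=C/C=C/C(=O)OCC | intermediate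
19 | (2E,4E,6E)-octa-2,4,6-trienoic acid | C/C=C/C=C/C=C/C(=O)O | intermediate
20 | (5S,6S,9R,10S)-9-(tert-butyldimethylsilyloxy)-11-oxodrim-7-en-6-yl (2E,4E,6E)-octa-2,4,6-trienoate (6α ester) | C/C=C/C=C/C=C/C(=O)O[C@H]1C=C(C)[C@](O[Si](C)(C)C(C)(C)C)(C=O)[C@@]2(C)CCCC(C)(C)[C@H]12 | intermediate
21 | (5S,6S,9R,10S)-9-hydroxy-11-oxodrim-7-en-6-yl (2E,4E,6E)-octa-2,4,6-trienoate | C/C=C/C=C/C=C/C(=O)O[C@H]1C=C(C)[C@](O)(C=O)[C@@]2(C)CCCC(C)(C)[C@H]12 | target

**Step count**

Total: 14 steps. Longest linear sequence: 12 steps (steps 1–10, 13 and 14); steps 11 and 12 are the side branch to acid 19.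

**Steps most likely to fail, with fallbacks**

Step 9 (key step). Possible failures are loss of the formyl group by nucleophile-induced C9–C11 cleavage (the C9 carbanion would be a stabilised dienolate), silyl migration within the enediolate, and incomplete equilibration at C5. The fallback replaces the base/enolate mode by a Lewis-acid/enol-silane mode. Starting from 12, soft enolisation with TBSOTf/Et3N (CH2Cl2, −78 °C) should give the 1,2-bis(silyloxy)alkene F1. Sc(OTf)3 (10 mol%, CH2Cl2, −40 → 0 °C, aqueous work-up) should then close ring B by an intramolecular Mukaiyama–Michael addition of C9 to C8 under the same allylic-strain control, the silyl oxocarbenium ion giving up its silyl group on work-up. A short treatment with the hindered guanidine equilibrates C5, and the material rejoins the route at 14.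

Step 13. Possible failures are E2 loss of the axial oxyphosphonium group with the antiperiplanar C5–H (giving a 5,7-diene), esterification with retention through an acyloxyphosphonium ion, and sluggish reaction of the weakly acidic trienoic acid. The fallback decouples inversion from acylation. Starting from 15, a Mitsunobu reaction with the more acidic 4-nitrobenzoic acid should give the 6α-(4-nitrobenzoate) F3. K2CO3/MeOH (0 °C) frees the equatorial 6α-alcohol F4. Yamaguchi acylation of this unhindered alcohol with 19 (2,4,6-trichlorobenzoyl chloride, Et3N, DMAP, PhMe) rejoins the route at 20.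

Step 10. Possible failures are competing reduction of the aldehyde (insufficient hydration of the hindered α-silyloxy aldehyde) and 1,4-reduction of the enone. The fallback is exhaustive reduction followed by site-selective re-oxidation. Starting from 14, NaBH4/CeCl3·7H2O in MeOH (0 °C) should reduce both carbonyl groups to the 6β,11-diol F2. Aerobic oxidation with [Cu(MeCN)4]OTf, 2,2′-bipyridine, TEMPO and N-methylimidazole (MeCN, air), a system that oxidises primary but not secondary alcohols, should restore the aldehyde and rejoin the route at 15.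

**Further compounds**

F1 | step 9 | 1-[1,2-bis(tert-butyldimethylsilyloxy)ethenyl]-substituted ynone: 1-{2-[1,2-bis(tert-butyldimethylsilyloxy)ethenyl]-2,6,6-trimethylcyclohexyl}but-2-yn-1-one (C10 as in 4; C5 epimers, alkene isomers) | CC(C)(C)[Si](C)(C)OC=C(O[Si](C)(C)C(C)(C)C)[C@@]1(C)CCCC(C)(C)C1C(=O)C#CC
F2 | step 10 | (5S,6R,9R,10S)-9-(tert-butyldimethylsilyloxy)drim-7-ene-6,11-diol (6β-OH) | O[C@@H]1C=C(C)[C@](O[Si](C)(C)C(C)(C)C)(CO)[C@@]2(C)CCCC(C)(C)[C@H]12
F3 | step 13 | (5S,6S,9R,10S)-9-(tert-butyldimethylsilyloxy)-11-oxodrim-7-en-6-yl 4-nitrobenzoate (6α ester) | O=C(O[C@H]1C=C(C)[C@](O[Si](C)(C)C(C)(C)C)(C=O)[C@@]2(C)CCCC(C)(C)[C@H]12)c1ccc(cc1)[N+](=O)[O-]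
F4 | step 13 | (5S,6S,9R,10S)-9-(tert-butyldimethylsilyloxy)-6-hydroxydrim-7-en-11-al (6α-OH) | O[C@H]1C=C(C)[C@](O[Si](C)(C)C(C)(C)C)(C=O)[C@@]2(C)CCCC(C)(C)[C@H]12
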